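## Retrosynthetic overview

1. Ring letters: A = terminal pyrrole, B = methoxy-2H-pyrrole, C = bridged pyrrole, D = tetrahydropyran, E = twelve-membered ansa ring. The meso carbon is the CH of ring D that bears ring C.
2. Ring D is cut at two adjacent bonds, O–C(spiro) and C(spiro)–C(meso). This gives an ansa-bridged γ-hydroxy 2-acylpyrrole (rings C and E, two stereocentres) and achiral 4-methoxy-2,2'-bipyrrole (rings A and B), to be joined in a formal [5+1] annulation with loss of water.
3. Enabling feature: the spiro carbon is C2 of ring B, flanked by N1 and the methoxy-bearing C3, so it is first the most nucleophilic α-carbon of the bipyrrole and later the electrophilic end of an azafulvenium. The meso carbon beside it is an acylpyrrole carbonyl carbon, and the ring-D oxygen lies 1,4 to the meso and 1,5 to the spiro carbon, so it can activate the ketone as a five-membered oxocarbenium ion and then move over to close ring D.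
4. The hydroxy ketone gets ring E by ring-closing metathesis and hydrogenation of a diene made from a 5-lithiated 2-(hex-5-enyl)pyrrole and trans-α-allyl-(S)-γ-valerolactone, which supplies both stereocentres. The bipyrrole comes from 4-methoxy-3-pyrrolin-2-one and pyrrole.
5. Order of rings: A, B and C are bought as heterocycles, E is closed in step 6, D last in step 9.

Key step: step 9

Assumption: enantiopure (S)-γ-valerolactone is taken as a purchasable material, and the E/Z mixture from the metathesis is carried on unseparated because the alkene is saturated in the next step.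

## Route

Step 1
Reactants: 1 pyrrole
Product: 3 1-{[2-(trimethylsilyl)ethoxy]methyl}-1H-pyrrole (N-SEM-pyrrole), via sodium pyrrolide 2 (not isolated)
Conditions: NaH, DMF, 0 °C; SEMCl, 0 °C → rt
Reagents that add atoms: SEMCl (2-(trimethylsilyl)ethoxymethyl chloride), C[Si](C)(C)CCOCCl
Why: N-Alkylation of the pyrrolide anion (SN2 at the chloromethyl ether) is a standard protection, the SEM oxygen will direct the two α-lithiations that follow, and no stereocentre is formed.

Step 2
Reactants: 3 N-SEM-pyrrole; 4 6-bromo-1-hexene
Product: 6 2-(hex-5-en-1-yl)-1-{[2-(trimethylsilyl)ethoxy]methyl}-1H-pyrrole, via 2-lithio-N-SEM-pyrrole 5 (not isolated)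
Conditions: n-BuLi, THF, −78 → 0 °C; then 4, DMPU, −78 °C → rt
Reagents that add atoms: none
Why: Directed α-lithiation of an N-SEM-pyrrole followed by SN2 alkylation with an unhindered primary bromide is established chemistry, the remote terminal alkene is inert to the organolithium, and no stereocentre is formed.

Step 3
Reactants: 7 (S)-γ-valerolactone; 8 allyl bromide
Product: 10 (3S,5S)-5-methyl-3-(prop-2-en-1-yl)oxolan-2-one (3,5-trans), via lithium enolate 9 (not isolated)
Conditions: LiN(iPr)2 (commercial solution), THF, −78 °C; then 8, −78 → −40 °C
Reagents that add atoms: none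
Why: Kinetic lactone enolate alkylation under 1,3-asymmetric induction, in which allyl bromide approaches the planar enolate 9 on the face opposite the C5 methyl group and should set the new C3 centre as S (3,5-trans), the minor cis isomer being removable by chromatography.

Step 4
Reactants: 6 2-(hex-5-en-1-yl)-N-SEM-pyrrole; 10 trans-allyl lactone
Product: 12 (2S,4S)-1-[5-(hex-5-en-1-yl)-1-{[2-(trimethylsilyl)ethoxy]methyl}-1H-pyrrol-2-yl]-4-hydroxy-2-(prop-2-en-1-yl)pentan-1-one, via 5-lithiopyrrole 11 (not isolated)
Conditions: n-BuLi, THF, 0 °C; then 10, −78 °C; AcOH quench at −78 °C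
Reagents that add atoms: none
Why: Directed lithiation at the only free α-position and 1,2-addition of the heteroaryllithium to the lactone carbonyl (ring-opening acylation by a lactone) give the ketone and free the alcohol in one event without an oxygen protecting group, while the low temperature and the cold acidic quench hold back a second addition and enolisation so that both stereocentres are carried over unchanged.

Step 5
Reactants: 12 N-SEM hydroxy ketone
Product: 13 (2S,4S)-1-[5-(hex-5-en-1-yl)-1H-pyrrol-2-yl]-4-hydroxy-2-(prop-2-en-1-yl)pentan-1-one
Conditions: Bu4NF, THF, 50 °C; aqueous work-up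
Reagents that add atoms: none
Why: Fluoride-triggered fragmentation of the SEM group is eased by the good acylpyrrolide leaving group, the delocalised anion that results should suppress enolisation towards the α-stereocentre, and a free N–H keeps the interior of the ring closed next uncongested.

Step 6
Reactants: 13 hydroxy ketone diene
Product: 14 (3S)-3-[(2S)-2-hydroxypropyl]-14-azabicyclo[9.2.1]tetradeca-1(13),5,11-trien-2-one (E/Z mixture)
Conditions: second-generation Grubbs catalyst (H2IMes)(PCy3)Cl2Ru=CHPh (5 mol %), CH2Cl2 (0.001 M), reflux
Reagents that add atoms: none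
Why: Ring-closing metathesis of two unhindered terminal alkenes at high dilution closes the twelve-membered ansa ring E, the catalyst tolerates the free alcohol and the non-basic acylpyrrole N–H, the alkene geometry is erased in step 7, and no stereocentre is touched.

Step 7
Reactants: 14 macrocyclic alkene
Product: 15 (3S)-3-[(2S)-2-hydroxypropyl]-14-azabicyclo[9.2.1]tetradeca-1(13),11-dien-2-one (ansa-bridged hydroxy ketone)
Conditions: H2 (1 atm), Pd/C, EtOAc, rt
Reagents that add atoms: none
Why: Heterogeneous hydrogenation saturates the isolated disubstituted alkene much faster than the vinylogous-amide-like acylpyrrole, and no stereocentre is formed or touched.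

Step 8
Reactants: 16 4-methoxy-3-pyrrolin-2-one; 1 pyrrole (excess)
Product: 18 4-methoxy-1H,1'H-2,2'-bipyrrole, via imidoyl triflate 17 (not isolated)
Conditions: Tf2O, CH2Cl2, 0 °C; then 1, 0 °C → rt; aq NaHCO3; used promptly
Reagents that add atoms: none
Why: Vilsmeier–Haack-type condensation in which O-triflation turns the lactam into the iminium-type electrophile 17, pyrrole attacks through C2 and the resulting 2H-pyrrole tautomerises to the aromatic bipyrrole (the known pyrrolinone-plus-pyrrole entry to 2,2'-bipyrroles), with no stereocentre formed.

Step 9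
Reactants: 15 ansa-bridged hydroxy ketone; 18 4-methoxy-2,2'-bipyrrole
Product: 22 premarineosin A, via alkoxy-azafulvenium ion 19 (not isolated), via dipyrrolyl oxolane 20 (not isolated), via seco-prodiginine 21 (not isolated)
Conditions: (1S)-(+)-10-camphorsulfonic acid (1.2 equiv), 4 Å molecular sieves, CH2Cl2, −20 °C, 15 first, then slow addition of 18, −20 → 0 °C; Et3N quench at 0 °C
Reagents that add atoms: none
Why: Proposed new method: the acid closes the hydroxyl group onto the protonated acylpyrrole carbonyl (5-exo-trig) and expels water to give the cyclic alkoxy-azafulvenium ion 19, C5 of bipyrrole 18 attacks it to make the hindered bond between the meso carbon and ring B (oxolane 20), the doubly pyrrole-stabilised C–O bond of 20 ionises again to the seco-prodiginine 21, and C-protonation of its meso carbon followed by 6-exo-trig addition of the freed hydroxyl to C2 of ring B (the C=N+ end of the A–B azafulvenium) closes ring D, so that one oxygen atom serves in turn as activator, leaving group and nucleophile and the temporary five-membered ring is exchanged for the six-membered one. The closest known reaction types are the acid-promoted condensation of 2-acylpyrroles with α-free pyrroles to meso-alkyl dipyrrins, the Friedel–Crafts capture of lactol-derived oxocarbenium ions by electron-rich heteroarenes and acid-equilibrated spiroketalisation; their merger and the dearomatising hydroalkoxylation of ring B are the new elements. The closure should be downhill because the ansa bridge turns the N–H of ring C into ring E, away from the nitrogen of ring B, and the tertiary carbon on the meso position clashes with the methoxy group, so that 21 can reach neither the planar nor the internally hydrogen-bonded geometry that normally stabilises a prodiginine, whereas 22 keeps the push–pull conjugation from ring A and the methoxy group to the C=N bond. The meso stereocentre is controlled by the neighbouring stereocentre and the bridge: allylic 1,3-strain holds the neighbouring C–H bond in the plane of the chromophore, the heptamethylene chain covers one face, and the proton should arrive on the open face that carries the hydroxypropyl arm, which places ring C and the chain trans-diequatorial on ring D, and since both epimers of 20 and both geometrical isomers of 21 pass through the same cation the step is stereoconvergent. The spiro centre is set under reversible, thermodynamic control: in the chair with the trans-diequatorial bridge the C-methyl group is axial, so only the unsubstituted sp2 nitrogen of ring B and not its methoxy-bearing carbon can lie syn-axial to it, and this is also the anomerically stabilised arrangement (ring-oxygen lone pair into the C–N antibonding orbital). The step needs site selectivity in 18, secured by the methoxy group that makes C5 (α to nitrogen, β to the enol-ether oxygen) its most nucleophilic carbon, and retention at the stereocentre next to the meso carbon, secured by the in-plane and thus poorly acidic C–H bond, by N–H rather than C–H loss as the preferred way for 19 and 21 to shed a proton, and by the low temperature.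

## Compound list

1 | pyrrole | c1cc[nH]c1 | starting material
2 | sodium pyrrol-1-ide | [Na+].c1cc[n-]c1 | intermediate
3 | 1-{[2-(trimethylsilyl)ethoxy]methyl}-1H-pyrrole | C[Si](C)(C)CCOCn1cccc1 | intermediate
4 | 6-bromo-1-hexene | C=CCCCCBr | starting material
5 | 2-lithio-1-{[2-(trimethylsilyl)ethoxy]methyl}-1H-pyrrole | [Li]c1cccn1COCC[Si](C)(C)C | intermediate
6 | 2-(hex-5-en-1-yl)-1-{[2-(trimethylsilyl)ethoxy]methyl}-1H-pyrrole | C=CCCCCc1cccn1COCC[Si](C)(C)C | intermediate
7 | (S)-γ-valerolactone, (5S)-5-methyloxolan-2-one | C[C@H]1CCC(=O)O1 | starting material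
8 | allyl bromide | C=CCBr | starting material
9 | lithium enolate of 7 | C[C@H]1CC=C([O-])O1.[Li+] | intermediate
10 | (3S,5S)-5-methyl-3-(prop-2-en-1-yl)oxolan-2-one (3,5-trans) | C[C@H]1C[C@H](CC=C)C(=O)O1 | intermediate
11 | 5-lithio derivative of 6 | [Li]c1ccc(CCCCC=C)n1COCC[Si](C)(C)C | intermediate
12 | (2S,4S)-1-[5-(hex-5-en-1-yl)-1-SEM-pyrrol-2-yl]-4-hydroxy-2-(prop-2-en-1-yl)pentan-1-one | C[C@H](O)C[C@H](CC=C)C(=O)c1ccc(CCCCC=C)n1COCC[Si](C)(C)C | intermediate
13 | (2S,4S)-1-[5-(hex-5-en-1-yl)-1H-pyrrol-2-yl]-4-hydroxy-2-(prop-2-en-1-yl)pentan-1-one | C[C@H](O)C[C@H](CC=C)C(=O)c1ccc(CCCCC=C)[nH]1 | intermediate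
14 | (3S)-3-[(2S)-2-hydroxypropyl]-14-azabicyclo[9.2.1]tetradeca-1(13),5,11-trien-2-one, E/Z mixture | C[C@H](O)C[C@@H]1CC=CCCCCc2ccc([nH]2)C1=O | intermediate
15 | (3S)-3-[(2S)-2-hydroxypropyl]-14-azabicyclo[9.2.1]tetradeca-1(13),11-dien-2-one | C[C@H](O)C[C@@H]1CCCCCCCc2ccc([nH]2)C1=O | intermediate
16 | 4-methoxy-3-pyrrolin-2-one (4-methoxy-1,5-dihydropyrrol-2-one) | COC1=CC(=O)NC1 | starting material
17 | 3-methoxy-2H-pyrrol-5-yl trifluoromethanesulfonate (present as its triflic acid salt) | COC1=CC(OS(=O)(=O)C(F)(F)F)=NC1 | intermediate
18 | 4-methoxy-1H,1'H-2,2'-bipyrrole | COc1c[nH]c(-c2ccc[nH]2)c1 | intermediate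
19 | cyclic alkoxy-azafulvenium (oxocarbenium) ion from 15, oxolane fused to ring E, camphorsulfonate as counter-ion | C[C@H]1C[C@@H]2CCCCCCCc3ccc([nH]3)C2=[O+]1 | intermediate
20 | oxolane whose C2 (the meso carbon) carries ring C and the 3-methoxy-5-(pyrrol-2-yl)pyrrol-2-yl group, both epimers at that carbon | C[C@H]1C[C@@H]2CCCCCCCc3ccc([nH]3)C2(O1)c4[nH]c(cc4OC)-c5ccc[nH]5 | intermediate
21 | seco-prodiginine: ansa-bridged meso-substituted prodiginine with a free (2S)-2-hydroxypropyl arm, E/Z mixture, drawn as free base | C[C@H](O)C[C@@H]1CCCCCCCc2ccc([nH]2)C1=C3N=C(c4ccc[nH]4)C=C3OC | intermediate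
22 | premarineosin A (spiro carbon R, O–CH(CH3) S, chain-bearing CH S, meso CH S) | COC1=CC(c2ccc[nH]2)=N[C@]12O[C@@H](C)C[C@@H]1CCCCCCCc3ccc([nH]3)[C@H]12 | target

## Step count and risks

Total step count: 9. Longest linear sequence: 7 steps (1, 2, 4, 5, 6, 7, 9). Steps 3 and 8 are one-step branches.

**Step 9 (Proposed new method).**
- What may go wrong:
  - The cascade may stall at the open, coloured chromophore.
  - The acid-sensitive bipyrrole may oligomerise before it is captured.
  - Protonation of the meso carbon may show poor facial selectivity.
  - The stereocentre next to the meso carbon may erode through proton loss from the cationic intermediates.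
- The fallback uses known reaction types only, sets out from 15 and 16 and returns at 22. It brings ring B in at the lactam oxidation level and attaches ring A last.
- Lactam 16 is silylated (Me3SiOTf, Et3N, CH2Cl2, 0 °C) to 4-methoxy-2-(trimethylsilyloxy)-1H-pyrrole F1.
- Ketone 15 is ionised with Me3SiOTf at −78 °C and captured by F1 in a vinylogous Mukaiyama-type addition to an oxocarbenium ion. This gives the oxolanyl pyrrolinone F2 as a mixture of epimers.
- CF3CO2H in CH2Cl2 opens the oxolane by E1 elimination to the hydroxy alkylidene-pyrrolinone F3.
- The enamide of F3 is protonated at the meso carbon to an N-acyliminium ion that the hydroxyl group traps (6-exo-trig N-acyliminium spirocyclisation). This gives the spiro-lactam F4, ring D again being the last ring closed.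
- The condensation of step 8 (Tf2O, CH2Cl2, −78 → 0 °C; then 1) finally converts the lactam carbonyl of F4 into the 2-pyrrolyl imine of 22.

**Step 6.**
- What may go wrong: intermolecular metathesis (oligomerisation) may outrun closure of the strained ansa ring, or alkene migration before closure may cause ring contraction.
- The fallback sets out from 3 and 7 and returns at 15. It closes ring E at the bond between ring C and the chain by B-alkyl Suzuki–Miyaura macrocyclisation, which also makes step 7 unnecessary.
- Compound 3 is dibrominated (NBS, 2 equiv, THF, −78 °C) to 2,5-dibromo-1-SEM-pyrrole F5.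
- Lactone 7 is alkylated as in step 3 with 7-bromo-1-heptene (C=CCCCCCBr; LiN(iPr)2, THF/DMPU) to the trans-heptenyl lactone F6.
- Single bromine–lithium exchange on F5 (n-BuLi, 1 equiv, THF, −78 °C) and addition to F6 as in step 4 give the N-SEM bromo ketone F7.
- Bu4NF as in step 5 gives the N–H bromo ketone F8.
- Hydroboration of the terminal alkene (9-BBN-H in excess to allow for the O–H and N–H groups, THF) gives the B-alkyl borane F9.
- F9 is added slowly to Pd(dppf)Cl2, AsPh3 and Cs2CO3 in DMF/THF/H2O and should close directly to 15.

**Step 4.**
- What may go wrong: the basic heteroaryllithium may enolise the lactone, with loss of material and erosion of the α-stereocentre, or it may add twice.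
- The fallback sets out from 10 and 6 and returns at 13. It transfers the acyl group from a Weinreb amide.
- Lactone 10 is opened with MeONHMe·HCl and Me2AlCl (CH2Cl2, 0 °C) to the hydroxy Weinreb amide F10.
- F10 is silylated at once (TBSCl, imidazole, DMF) to the silyl ether F11 so that relactonisation is blocked.
- Organolithium 11, generated from 6 as in step 4, adds once to F11 through the chelated tetrahedral adduct and gives the doubly silicon-protected ketone F12.
- Bu4NF (THF, 50 °C) removes both silicon groups in one operation and delivers 13.

## Further compounds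

F1 | step 9 | 4-methoxy-2-(trimethylsilyloxy)-1H-pyrrole | COc1c[nH]c(O[Si](C)(C)C)c1
F2 | step 9 | oxolanyl pyrrolinone: 4-methoxy-1,5-dihydropyrrol-2-one bound through C5 to the meso carbon of the ring-E-fused oxolane, mixture of epimers at the two new centres | C[C@H]1C[C@@H]2CCCCCCCc3ccc([nH]3)C2(O1)C4NC(=O)C=C4OC
F3 | step 9 | hydroxy alkylidene-pyrrolinone (5-ylidene-4-methoxypyrrol-2-one on the meso carbon, free (2S)-2-hydroxypropyl arm), E/Z mixture | C[C@H](O)C[C@@H]1CCCCCCCc2ccc([nH]2)C1=C3NC(=O)C=C3OC
F4 | step 9 | spiro-lactam with rings B (as lactam), C, D and E of the target and the same four configurations | COC1=CC(=O)N[C@]12O[C@@H](C)C[C@@H]1CCCCCCCc3ccc([nH]3)[C@H]12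
F5 | step 6 | 2,5-dibromo-1-{[2-(trimethylsilyl)ethoxy]methyl}-1H-pyrrole | Brc1ccc(Br)n1COCC[Si](C)(C)C
F6 | step 6 | (3S,5S)-3-(hept-6-en-1-yl)-5-methyloxolan-2-one | C[C@H]1C[C@H](CCCCCC=C)C(=O)O1
F7 | step 6 | (2S)-1-(5-bromo-1-SEM-pyrrol-2-yl)-2-[(2S)-2-hydroxypropyl]non-8-en-1-one | C[C@H](O)C[C@H](CCCCCC=C)C(=O)c1ccc(Br)n1COCC[Si](C)(C)C
F8 | step 6 | (2S)-1-(5-bromo-1H-pyrrol-2-yl)-2-[(2S)-2-hydroxypropyl]non-8-en-1-one | C[C@H](O)C[C@H](CCCCCC=C)C(=O)c1ccc(Br)[nH]1
F9 | step 6 | B-alkyl-9-BBN adduct of F8 (boron on the terminal carbon) | C[C@H](O)C[C@H](CCCCCCCB1C2CCCC1CCC2)C(=O)c1ccc(Br)[nH]1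
F10 | step 4 | (2S,4S)-4-hydroxy-N-methoxy-N-methyl-2-(prop-2-en-1-yl)pentanamide | C[C@H](O)C[C@H](CC=C)C(=O)N(C)OC
F11 | step 4 | (2S,4S)-4-(tert-butyldimethylsilyloxy)-N-methoxy-N-methyl-2-(prop-2-en-1-yl)pentanamide | C[C@H](O[Si](C)(C)C(C)(C)C)C[C@H](CC=C)C(=O)N(C)OC
F12 | step 4 | O-TBS ether of 12 | C[C@H](O[Si](C)(C)C(C)(C)C)C[C@H](CC=C)C(=O)c1ccc(CCCCC=C)n1COCC[Si](C)(C)C
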